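| flask | starting material | gas phase | protic impurity | catalyst | remark | time |
|---|---|---|---|---|---|---|
| Monday's | 20 mM | 1.9 mM (held) | 20 mM | 20 µM | run made earlier |  |
| Friday's | 20 mM | 1.9 mM (held) | 20 mM | 30 µM | run made earlier |  |
| Tuesday's | 20 mM | 1.9 mM (held) | 10 mM | 40 µM | run made earlier |  |
| flask | 20 mM | 1.9 mM (held) | 20.0 mM | 40 µM |  | 8.0 h |

- Monday's (time / h: target / %): 0.417: 3; 1.33: 8; 2.50: 11; 4.00: 13; 5.00: 16; 6.00: 19
- Friday's (time / h: target / %): 0.417: 2; 1.33: 8; 2.50: 14; 4.00: 19; 5.00: 18; 6.00: 24
- Tuesday's (time / h: target / %): 1.33: 14; 2.50: 21; 4.00: 31; 5.00: 35; 6.00: 37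

(standard deviation of a reading: 1.5 percentage points)

- at the start none of the gas phase is in solution

- target at 8.0 h, in percent of the starting material charged
- concentration of dissolved gas in solution at 8.0 h, in percent of saturation

1. Target, as a fraction of the starting material charged, equals turnovers times the catalyst charge taken as the same kind of fraction. That is bookkeeping, whatever the rate.

2. So you fold reading and charges into one number. At 6.00 h, Friday's run gives 160 turnovers, target made per catalyst charged (the turnover number). Monday's run gives 190, more than Friday's. Each carries the scatter of a reading.

3. Is one number enough? Tuesday's run, with half the protic impurity and more catalyst, counts 185, above Friday's. So across these runs it is not, and you carry Friday's count, whose protic impurity is also this flask's.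

4. This flask's catalyst is 0.200% of the starting material. It has more catalyst than Friday's run, and Friday's count, with more catalyst than Monday's, read lower, but this flask also has longer to run. I set these against each other, which is a guess, and reckon 32.0%.

5. The forecast is 32% of target and 92% of saturation, since “the solution stays near saturation”.

The flask gives 29.8% of target and 98.4% of saturation.

    starting material + dissolved gas + catalyst → catalyst + target (k = 5.12 × 10⁶ M⁻² h⁻¹)
    dissolved gas + catalyst ⇌ idle complex, settled at all times (K = 651 M⁻¹)
    starting material + dissolved gas → uncatalysed product (k = 61.3 M⁻¹ h⁻¹)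
    starting material + protic impurity → quenched substrate (k = 17.1 M⁻¹ h⁻¹)
    gas phase ⇌ dissolved gas, rate k5*(csat - [dissolved gas]) (kL = 5.07 h⁻¹)

The flask's count at 8.0 h is 149, below the 160 read from Friday's run at 6.00 h. With 0.016 mM of catalyst, the neighbour flask's carried count predicts 12.8%; it holds 15.0%, a count of 188, above Friday's. In the flask itself, 2.4% of the starting material stands at 8.00 h, and 0% at 80.0 h. Ten times the time adds 0.90 percentage points of target, reaching 30.7%, a count of 154.

(The runs stem from a simulated flask on assumed constants, noise included.)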